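Assumption: the target is read as (2S,6E,10E)-12-(3-formyl-2,4,5-trihydroxyphenyl)-2,6,10-trimethyldodeca-6,10-dienoic acid; benzene-1,2,4-triol, geranyl bromide and tert-butyl (S)-lactate are taken as catalogue materials.

**Retrosynthetic overview**
- Last step: one buffered silyl-triflate deprotection of a fully masked ester (three MOM ethers, a diethyl acetal, a tert-butyl ester).
- Key C2–C3 bond: the propionate α-carbon, normally a donor, is used as an acceptor (L-lactate triflate) and joined to a primary alkylmagnesium made in the same flask from a terminal vinyl group; SN2 inversion fixes (2S).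
- The vinyl group comes from vinylMgBr and an allylic bromide, itself from allylic oxidation of the E-methyl terminus of an aryl-geranyl unit; both E olefins are bought with geranyl bromide.
- Aryl C–C bonds: aryllithium plus geranyl bromide; the formyl carbon enters by directed ortho-metalation between two MOM ethers, directly as its acetal.
- No ring is formed; the benzene ring is bought as benzene-1,2,4-triol.

**Route**

Step 1
Reactants: 1 benzene-1,2,4-triol
Product: 2 1,2,4-tris(methoxymethoxy)benzene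
Conditions: NaH (3.6 equiv), MOMCl (3.6 equiv), DMF, 0 °C → rt, Ar
Reagents that add atoms: chloromethyl methyl ether (COCCl)
Why: Exhaustive Williamson O-alkylation of the trisodium phenoxide (MOM protection) masks the air-sensitive triol and installs three ortho-directing groups.

Step 2
Reactants: 2 1,2,4-tris(methoxymethoxy)benzene
Product: 3 1-bromo-2,4,5-tris(methoxymethoxy)benzene
Conditions: NBS (1.0 equiv), MeCN, 0 °C
Reagents that add atoms: N-bromosuccinimide (BrN1C(=O)CCC1=O)
Why: Electrophilic aromatic bromination goes to C5, which is para to one MOM ether and ortho to another and, unlike C3, is not flanked by two substituents.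

Step 3
Reactants: 3 1-bromo-2,4,5-tris(methoxymethoxy)benzene; 4 geranyl bromide [(2E)-1-bromo-3,7-dimethylocta-2,6-diene]
Product: 6 1-[(2E)-3,7-dimethylocta-2,6-dien-1-yl]-2,4,5-tris(methoxymethoxy)benzene, via aryllithium 5 (not isolated)
Conditions: n-BuLi (1.05 equiv), THF, −78 °C; then CuBr·SMe2 (10 mol %), 4 (1.1 equiv), −78 → 0 °C
Reagents that add atoms: none
Why: Bromine–lithium exchange followed by CuBr·SMe2-catalysed SN2 allylation at the primary carbon of geranyl bromide forms the aryl–CH2 bond and leaves the E olefin intact.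

Step 4
Reactants: 6 1-[(2E)-3,7-dimethylocta-2,6-dien-1-yl]-2,4,5-tris(methoxymethoxy)benzene
Product: 7 (2E,6E)-2,6-dimethyl-8-[2,4,5-tris(methoxymethoxy)phenyl]octa-2,6-dien-1-ol
Conditions: SeO2 (0.3 equiv), t-BuOOH (70% aq., 3 equiv), CH2Cl2, 0 °C → rt, stopped at about 70% conversion
Reagents that add atoms: tert-butyl hydroperoxide (CC(C)(C)OO); selenium dioxide (O=[Se]=O, catalytic oxygen carrier)
Why: Riley allylic oxidation (ene reaction then [2,3]-sigmatropic shift) attacks the E-methyl group of the terminal, most electron-rich trisubstituted olefin and gives the E allylic alcohol.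

Step 5
Reactants: 7 (2E,6E)-2,6-dimethyl-8-[2,4,5-tris(methoxymethoxy)phenyl]octa-2,6-dien-1-ol
Product: 8 1-[(2E,6E)-8-bromo-3,7-dimethylocta-2,6-dien-1-yl]-2,4,5-tris(methoxymethoxy)benzene
Conditions: CBr4 (1.3 equiv), PPh3 (1.3 equiv), CH2Cl2, 0 °C; used at once
Reagents that add atoms: carbon tetrabromide (BrC(Br)(Br)Br)
Why: Appel bromination converts the primary allylic alcohol into the bromide under neutral conditions without allylic transposition or loss of E geometry.

Step 6
Reactants: 8 1-[(2E,6E)-8-bromo-3,7-dimethylocta-2,6-dien-1-yl]-2,4,5-tris(methoxymethoxy)benzene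
Product: 9 1-[(2E,6E)-3,7-dimethyldeca-2,6,9-trien-1-yl]-2,4,5-tris(methoxymethoxy)benzene
Conditions: CH2=CHMgBr (1.5 equiv), Li2CuCl4 (5 mol %), THF, −40 → 0 °C, fast addition
Reagents that add atoms: vinylmagnesium bromide (C=C[Mg]Br)
Why: Kochi-type Li2CuCl4-catalysed Grignard coupling substitutes the primary allylic bromide at the α-carbon and installs the terminal vinyl group with retention of the E olefin.

Step 7
Reactants: 9 1-[(2E,6E)-3,7-dimethyldeca-2,6,9-trien-1-yl]-2,4,5-tris(methoxymethoxy)benzene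
Product: 12 1-(diethoxymethyl)-3-[(2E,6E)-3,7-dimethyldeca-2,6,9-trien-1-yl]-2,5,6-tris(methoxymethoxy)benzene, via aryllithium 10 (not isolated), via arylmagnesium bromide 11 (not isolated)
Conditions: n-BuLi (1.2 equiv), THF, 0 °C, 1 h; MgBr2·OEt2 (1.3 equiv), 0 °C; PhOCH(OEt)2 (1.5 equiv), 0 °C → rt; aq. NaHCO3 work-up
Reagents that add atoms: diethyl phenyl orthoformate (CCOC(OCC)Oc1ccccc1)
Why: Directed ortho-metalation occurs at the C–H flanked by two MOM ethers, and after transmetalation the aryl Grignard displaces phenoxide from the orthoformate (Bodroux–Chichibabin-type formylation), so the aldehyde carbon enters directly as its diethyl acetal.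

Step 8
Reactants: 13 tert-butyl (2S)-2-hydroxypropanoate
Product: 14 tert-butyl (2S)-2-{[(trifluoromethyl)sulfonyl]oxy}propanoate
Conditions: Tf2O (1.1 equiv), 2,6-lutidine (1.2 equiv), CH2Cl2, −78 → 0 °C
Reagents that add atoms: trifluoromethanesulfonic anhydride (FC(F)(F)S(=O)(=O)OS(=O)(=O)C(F)(F)F)
Why: O-Triflation of the secondary alcohol leaves the C–O bond untouched, so the (S) configuration is retained and the α-carbon of the ester becomes a strong electrophile.

Step 9
Reactants: 12 1-(diethoxymethyl)-3-[(2E,6E)-3,7-dimethyldeca-2,6,9-trien-1-yl]-2,5,6-tris(methoxymethoxy)benzene; 14 tert-butyl (2S)-2-{[(trifluoromethyl)sulfonyl]oxy}propanoate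
Product: 16 tert-butyl (2S,6E,10E)-12-[3-(diethoxymethyl)-2,4,5-tris(methoxymethoxy)phenyl]-2,6,10-trimethyldodeca-6,10-dienoate, via alkylmagnesium bromide 15 (not isolated)
Conditions: c-C5H9MgBr (1.3 equiv), FeCl3 (2.5 mol %), CuBr (5 mol %), PBu3 (10 mol %), Et2O/THF, 0 °C → rt; then ZnCl2 (5 mol %), 14 (1.6 equiv), THF, 0 °C
Reagents that add atoms: none
Why: FeCl3/CuBr-catalysed alkene–Grignard exchange (transfer hydromagnesiation) converts only the monosubstituted vinyl group into the primary alkylmagnesium bromide, whose triorganozincate then displaces triflate from the α-carbon of 14 in a ZnCl2-catalysed enantiospecific SN2 coupling with inversion, which gives the (2S) ester because the new CH2 group ranks below the ester carbon whereas the departing triflate ranked above it.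

Step 10
Reactants: 16 tert-butyl (2S,6E,10E)-12-[3-(diethoxymethyl)-2,4,5-tris(methoxymethoxy)phenyl]-2,6,10-trimethyldodeca-6,10-dienoate
Product: 18 (2S,6E,10E)-12-(3-formyl-2,4,5-trihydroxyphenyl)-2,6,10-trimethyldodeca-6,10-dienoic acid, via persilylated bipyridinium salt 17 (not isolated)
Conditions: TMSOTf (10 equiv), 2,2'-bipyridyl (12 equiv), CH2Cl2, 0 °C → rt, Ar; then degassed H2O, rt
Reagents that add atoms: water (O)
Why: TMSOTf buffered by 2,2'-bipyridyl cleaves the three aryl MOM ethers to silyl ethers, the acetal to a pyridinium salt and the tert-butyl ester to a silyl ester without protic acid, so water then releases the triol, the aldehyde and the acid while the acid-sensitive olefins and the C2 stereocentre stay untouched.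

**Compound list**

1 | benzene-1,2,4-triol | Oc1ccc(O)c(O)c1 | starting material
2 | 1,2,4-tris(methoxymethoxy)benzene | COCOc1ccc(OCOC)c(OCOC)c1 | intermediate
3 | 1-bromo-2,4,5-tris(methoxymethoxy)benzene | COCOc1cc(OCOC)c(OCOC)cc1Br | intermediate
4 | geranyl bromide, (2E)-1-bromo-3,7-dimethylocta-2,6-diene | CC(C)=CCC/C(C)=C/CBr | starting material
5 | [2,4,5-tris(methoxymethoxy)phenyl]lithium | COCOc1cc(OCOC)c(OCOC)cc1[Li] | intermediate
6 | 1-[(2E)-3,7-dimethylocta-2,6-dien-1-yl]-2,4,5-tris(methoxymethoxy)benzene | CC(C)=CCC/C(C)=C/Cc1cc(OCOC)c(OCOC)cc1OCOC | intermediate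
7 | (2E,6E)-2,6-dimethyl-8-[2,4,5-tris(methoxymethoxy)phenyl]octa-2,6-dien-1-ol | OC/C(C)=C/CC/C(C)=C/Cc1cc(OCOC)c(OCOC)cc1OCOC | intermediate
8 | 1-[(2E,6E)-8-bromo-3,7-dimethylocta-2,6-dien-1-yl]-2,4,5-tris(methoxymethoxy)benzene | BrC/C(C)=C/CC/C(C)=C/Cc1cc(OCOC)c(OCOC)cc1OCOC | intermediate
9 | 1-[(2E,6E)-3,7-dimethyldeca-2,6,9-trien-1-yl]-2,4,5-tris(methoxymethoxy)benzene | C=CC/C(C)=C/CC/C(C)=C/Cc1cc(OCOC)c(OCOC)cc1OCOC | intermediate
10 | {3-[(2E,6E)-3,7-dimethyldeca-2,6,9-trien-1-yl]-2,5,6-tris(methoxymethoxy)phenyl}lithium | C=CC/C(C)=C/CC/C(C)=C/Cc1cc(OCOC)c(OCOC)c([Li])c1OCOC | intermediate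
11 | {3-[(2E,6E)-3,7-dimethyldeca-2,6,9-trien-1-yl]-2,5,6-tris(methoxymethoxy)phenyl}magnesium bromide | C=CC/C(C)=C/CC/C(C)=C/Cc1cc(OCOC)c(OCOC)c([Mg]Br)c1OCOC | intermediate
12 | 1-(diethoxymethyl)-3-[(2E,6E)-3,7-dimethyldeca-2,6,9-trien-1-yl]-2,5,6-tris(methoxymethoxy)benzene | C=CC/C(C)=C/CC/C(C)=C/Cc1cc(OCOC)c(OCOC)c(C(OCC)OCC)c1OCOC | intermediate
13 | tert-butyl (2S)-2-hydroxypropanoate | C[C@H](O)C(=O)OC(C)(C)C | starting material
14 | tert-butyl (2S)-2-{[(trifluoromethyl)sulfonyl]oxy}propanoate | C[C@H](OS(=O)(=O)C(F)(F)F)C(=O)OC(C)(C)C | intermediate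
15 | {(4E,8E)-10-[3-(diethoxymethyl)-2,4,5-tris(methoxymethoxy)phenyl]-4,8-dimethyldeca-4,8-dien-1-yl}magnesium bromide | Br[Mg]CCC/C(C)=C/CC/C(C)=C/Cc1cc(OCOC)c(OCOC)c(C(OCC)OCC)c1OCOC | intermediate
16 | tert-butyl (2S,6E,10E)-12-[3-(diethoxymethyl)-2,4,5-tris(methoxymethoxy)phenyl]-2,6,10-trimethyldodeca-6,10-dienoate | CC(C)(C)OC(=O)[C@@H](C)CCC/C(C)=C/CC/C(C)=C/Cc1cc(OCOC)c(OCOC)c(C(OCC)OCC)c1OCOC | intermediate
17 | trimethylsilyl (2S,6E,10E)-12-{3-[(2,2'-bipyridin-1-ium-1-yl)(ethoxy)methyl]-2,4,5-tris(trimethylsilyloxy)phenyl}-2,6,10-trimethyldodeca-6,10-dienoate trifluoromethanesulfonate | C[Si](C)(C)OC(=O)[C@@H](C)CCC/C(C)=C/CC/C(C)=C/Cc1cc(O[Si](C)(C)C)c(O[Si](C)(C)C)c(C(OCC)[n+]2ccccc2-c2ccccn2)c1O[Si](C)(C)C.[O-]S(=O)(=O)C(F)(F)F | intermediate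
18 | (2S,6E,10E)-12-(3-formyl-2,4,5-trihydroxyphenyl)-2,6,10-trimethyldodeca-6,10-dienoic acid | C/C(=C\Cc1cc(O)c(O)c(C=O)c1O)CC/C=C(\C)CCC[C@H](C)C(=O)O | target

**Step count**

Total: 10 steps. Longest linear sequence: 9 steps (1–7, 9, 10); step 8 is a one-step side branch.

**Three steps most likely to fail, each with a fallback**

Step 9 (key coupling). The iron hydride that carries the exchange can isomerise the skipped 1,4-diene into conjugation. Residual FeCl3, CuBr and PBu3 can also consume triflate 14 or open a radical path that erodes yield or enantiopurity. The fallback sets out from 12 and makes the carbon–magnesium bond stoichiometrically and free of transition-metal residues. Hydrozirconation of the vinyl group with Cp2Zr(H)Cl (THF, rt) and iodinolysis (I2, 0 °C) give 1-(diethoxymethyl)-3-[(2E,6E)-10-iodo-3,7-dimethyldeca-2,6-dien-1-yl]-2,5,6-tris(methoxymethoxy)benzene F1. Iodine–lithium exchange (t-BuLi, Et2O, −78 °C) and addition of MgBr2·OEt2 then give alkylmagnesium bromide 15, where the route is rejoined; ZnCl2-catalysed coupling with 14 leads on to 16.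

Step 4 (allylic oxidation). Conversion is moderate, and the internal olefin, the benzylic CH2 or the electron-rich ring may be attacked, or the alcohol over-oxidised. The fallback sets out from 3 and oxidises the terpene before the arene is attached. Geranyl acetate is oxidised under the same SeO2/t-BuOOH conditions to (2E,6E)-8-hydroxy-3,7-dimethylocta-2,6-dien-1-yl acetate F2. Separately, 3 is converted through aryllithium 5 and MgBr2·OEt2 into [2,4,5-tris(methoxymethoxy)phenyl]magnesium bromide F3. F3 (2.2 equiv, the first equivalent deprotonating the hydroxyl) displaces the primary allylic acetate of F2 under Li2CuCl4 catalysis (THF, −30 °C, fast addition), and the route is rejoined at 7.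

Step 10 (global deprotection). The tert-butyl ester may cleave more slowly than the MOM ethers and the acetal, and the free hydroxyhydroquinone is easily oxidised. The fallback sets out from 16 and separates the two events. Dilute aqueous HCl in THF/MeOH (40 °C, Ar) removes the acetal and the three MOM ethers to give tert-butyl (2S,6E,10E)-12-(3-formyl-2,4,5-trihydroxyphenyl)-2,6,10-trimethyldodeca-6,10-dienoate F4. Anhydrous ZnBr2 in CH2Cl2 (rt, Ar) then cleaves the tert-butyl ester, and the route is rejoined at 18.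

**Further compounds**

F1 | step 9 | 1-(diethoxymethyl)-3-[(2E,6E)-10-iodo-3,7-dimethyldeca-2,6-dien-1-yl]-2,5,6-tris(methoxymethoxy)benzene | ICCC/C(C)=C/CC/C(C)=C/Cc1cc(OCOC)c(OCOC)c(C(OCC)OCC)c1OCOC
F2 | step 4 | (2E,6E)-8-hydroxy-3,7-dimethylocta-2,6-dien-1-yl acetate | CC(=O)OC/C=C(\C)CC/C=C(\C)CO
F3 | step 4 | [2,4,5-tris(methoxymethoxy)phenyl]magnesium bromide | COCOc1cc(OCOC)c(OCOC)cc1[Mg]Br
F4 | step 10 | tert-butyl (2S,6E,10E)-12-(3-formyl-2,4,5-trihydroxyphenyl)-2,6,10-trimethyldodeca-6,10-dienoate | CC(C)(C)OC(=O)[C@@H](C)CCC/C(C)=C/CC/C(C)=C/Cc1cc(O)c(O)c(C=O)c1O
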